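## Analysis of the target

Target 35 is a 3,4-seco-diterpenoid joined to a pyridyl-pyrone. Its trans-fused carbocyclic core consists of ring A (C1–C6: C1 carries the isopropenyl group, C2 and C3 are CH2, C4 is the methyl-bearing ring-fusion carbon, C5 the ring-fusion CH, C6 a quaternary carbon) and ring B (C4, C5, C7H2, C8H=C9(CH3), C10). Two spiro rings are attached: a δ-lactone at C6 (C12H2–C13H2–C14(=O)–O–C15H2) and a dihydrofuranol at C10, whose ether oxygen sits on C4′ and whose carbinol carbon C11 sits on C3′ of a 6-(pyridin-3-yl)-2-pyrone. There are six stereocentres (C1, C4, C5, C6, C10, C11). The C4 methyl and C5–H are trans; C15 lies on the same face of ring A as the angular methyl (1,3-diaxial), C12 is equatorial, and the isopropenyl group at C1 is equatorial. At C10 the ether oxygen lies on the face of the angular methyl (pseudo-equatorial) and C11 is pseudo-axial, anti to that methyl; the C11 hydroxyl points to the C9 side of the dihydrofuran ring. Sensitive groups are the δ-lactone and the 2-pyrone (nucleophiles, base), the C11 carbinol (flanked by the enol-ether carbon C3′, so it ionises easily in acid), the tertiary allylic ether at C10, the isopropenyl alkene and the basic pyridine. The difficulty is congestion: C5 is flanked by two quaternary carbons (C4, C6), C10 is a third fully substituted carbon next to C4, and three rings meet at two spiro atoms. The strategy rests on ring B: C10 with its oxygen, flanked by the methyl-bearing carbons C4 and C9, has the substitution pattern of 2,6-dimethyl-1,4-benzoquinone 10 (with one surplus oxygen at C7), and ring A with C6, its acyl arm C12–C14 and an oxygenated C1 has the pattern of the vinyl enol lactone 9, so that bonds C3–C4 and C5–C6 can be made in one cycloaddition.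

## Retrosynthetic reasoning

**35 to 29 and 34.** The dihydrofuranol is cut at C11–C3′ and at O–C4′. This is the only cut that leaves the C10–O bond intact, so the configuration at C10 can be set earlier by carbon addition to a ketone. It gives the tertiary α-hydroxy aldehyde 29 and the hydroxypyrone 34. The forward reaction must add pyrone C3′ to the neopentyl aldehyde and close the ether by attack of the tertiary hydroxyl on C4′. C11 is the only stereocentre it has to set.

**29 to 25.** The C10–C11 bond is cut. Enone 25 needs a one-carbon unit delivered to C10 from the face anti to the axial C4 methyl. A sulfur-ylide epoxidation (26) does this with the oxygen left equatorial, and the ylide does not touch the lactone. Basic opening at the CH2 carbon (28) keeps the C10–O bond, and oxidation of the primary alcohol gives 29.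

**25 to 23.** The C8=C9 double bond is taken back to the saturated ketone 24. The detour is deliberate: while ring B is a hindered saturated ketone it is inert, so the isopropenyl group can be made from the equatorial methyl ketone 23 by methylenation without competition. The ketone can enolise only toward C9, so the alkene returns regiospecifically.

**23 to 17.** One hydrogenation is asked to reduce both conjugated alkenes of 21 and to cleave the benzyl ether; the freed C15 hydroxyl then lactonises onto the methyl ester. This avoids a chemoselective conjugate reduction of one enone beside another and avoids Lewis-acid debenzylation in the presence of the isopropenyl group. The acetyl group of 21 comes from ketone 17 through enol triflate 19 and a cross-coupling with an acetyl-anion equivalent. Triflate formation is regiospecific because C6 is quaternary.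

**17 to 12.** The surplus C7 oxygen is removed while ring A is still masked as the enol lactone, which protects both the C1 ketone and the acid. The unhindered C7 carbonyl of 12 is reduced (13), acetylated (14), and the γ-acetoxy enone is cleaved reductively (16). Only then is the enol lactone opened by methanolysis to 17. The benzyl ether is kept because a free C15 hydroxyl next to a C1 ketone invites retro-aldol loss and hemiketal formation.

**12 to 11.** The trans ring fusion is traced to the cis adduct. C5–H is α to the C7 carbonyl and vinylogously activated by the C10 carbonyl, so it can be epimerised. C4 is quaternary, so the adduct cannot aromatise.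

**11 to 9 and 10 (key disconnection).** Bonds C3–C4 and C5–C6 are cut. This removes ring A and both quaternary carbons in one step and leads to a commercially available quinone and a small achiral diene. The forward cycloaddition has to control regiochemistry, endo topology and absolute configuration; the last is left to a chiral boron Lewis acid.

**9 to 1, 3 and 6.** The enol lactone comes from keto acid 8, which can enolise only toward C4. Compound 8 comes from vinyl addition (6) to the Weinreb amide acid 5, and 5 from alkylation of the dianion of 2 with 3; 2 is the ring-opening product of 1. A route through an enamine Michael addition of a β-benzyloxy aldehyde to an acrylate was set aside, because β-alkoxy aldehydes tend to eliminate under amine catalysis.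

**34 to 30 and 31.** The pyrone ring is cut at the lactone C–O bond and at C5′–C6′, which leads to the diketo ester 33 and on to the γ-acylation of 30 by 31.

## Alternatives that were turned down

**Alternative 1:** The carbocyclic core plus one extra ring is traced to an acyclic (S)-epoxy tetraene acetate A2. In the forward step Cp2TiCl (trivalent titanium, made from Cp2TiCl2 and Mn) opens the epoxide to a tertiary radical that closes three six-membered rings through the three trisubstituted alkenes and ends as an exocyclic methylene, giving the tricyclic hydroxy acetate A1.
- For it: three rings and four stereocentres from an open chain in one step; the trans ring fusion arises directly from the alkene geometry, so no epimerisation is needed; the absolute configuration comes from one epoxide. On ring count per step and on the ring fusion it is stronger than the chosen route.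
- Against it for this target: the gem-dimethyl carbinol ring of A1 is built only to be cleaved again to the lactone and the isopropenyl group. C10 arrives as a CH without oxygen, and oxidising it later (for instance α-hydroxylation of the C11 aldehyde) would bring the oxygen in from the open face anti to the angular methyl, which is the wrong C10 epimer. The exocyclic alkene must be moved into the ring. A2 is a modified geranylgeranyl chain with one methyl replaced by a silyloxymethyl group and needs its own multistep synthesis.
- Comparison: the chosen strategy gives up the one-step polycyclisation, but delivers C10 as a ketone, C1 as a masked ketone and the acyl arm at the right oxidation level from commercially available 10.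

**Alternative 2:** Rings A and B are traced to the open-chain nitro triene A4, which already carries the spiro lactone and the isopropenyl group. On heating, the (E)-nitroalkene adds to the tethered (E,E)-diene, forming C4–C5 and C9–C10, to give the trans-fused nitro-octalin spiro-lactone A3.
- For it: both carbocycles form together, the lactone and isopropenyl are in place beforehand, and the nitro group marks C10 for later oxygenation. It needs no removal of a surplus oxygen and no conversion of a ring ketone into isopropenyl, and is stronger than the chosen route on both points.
- Against it: A4 contains the vicinal C1 tertiary and C6 quaternary stereocentres and two geometrically defined alkene units, all of which must be made by separate asymmetric chemistry before the key step. The cycloaddition then has to form the C4 quaternary carbon next to the neopentyl C5 under substrate control alone. The alkene of A3 sits at C7=C8 with a C9 stereocentre and has to be transposed, and the secondary nitro group still needs a Nef-type conversion.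
- Comparison: the chosen route spends steps after the cycloaddition, but takes three core stereocentres from one catalytic event on simple achiral partners.

**Alternative 3:** The lactone C14–O bond and the isopropenyl group are traced to the tricyclic hydroxymethyl ketone A6. The angular CH2OH and H2O2 convert the ketone into a bridged hydroperoxy ketal; FeSO4 and Cu(OAc)2 (divalent iron, divalent copper) then break the bond between the carbonyl carbon and the gem-dimethyl carbon, giving the spiro-lactone enone A5.
- For it: lactone and isopropenyl appear in one operation, where the chosen route needs about five steps for the same change; on this point the alternative is clearly stronger. A5 is the same compound as 25, so the end game would be identical.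
- Against it: A6 is a tricycle with an angular hydroxymethyl group, a trans ring fusion and a ring B enone, and the alternative does not say how it is reached; a third carbocycle would be built only to be opened. The radical fragmentation must also tolerate the enone and allylic hydrogens, and the hindered ketone may be slow to form the peroxy ketal.
- Comparison: the chosen strategy builds the seco skeleton directly, because the enol lactone 9 already contains the opened acyl arm, and it supplies the absolute configuration catalytically.

Key step: step 5

Assumption: by the C–H···O two-point binding model the catalyst derived from (S)-α,α-diphenylprolinol is taken to give 11 in the configuration drawn; should the sense of induction be the opposite, the (R)-catalyst is used with no other change.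

## Route

Step 1
Reactants: 1 glutaric anhydride
Product: 2 5-[methoxy(methyl)amino]-5-oxopentanoic acid
Conditions: MeNHOMe·HCl, Et3N, CH2Cl2, 0 °C to rt; 1 M HCl work-up
Reagents that add atoms: N,O-dimethylhydroxylamine hydrochloride, CNOC.Cl
Why: Aminolysis of a symmetrical cyclic anhydride opens one acyl–oxygen bond and leaves the other carbonyl as the free acid, so the two chain ends are differentiated without protecting groups (Weinreb amide formation).

Step 2
Reactants: 2 5-[methoxy(methyl)amino]-5-oxopentanoic acid; 3 benzyl chloromethyl ether
Product: 5 rac-4-[(benzyloxy)methyl]-5-[methoxy(methyl)amino]-5-oxopentanoic acid, via dilithium enolate carboxylate 4 (not isolated)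
Conditions: LiN(iPr)2 (2.2 equiv), THF, −78 °C; then 3, −78 to −40 °C; NH4Cl, then pH 3
Reagents that add atoms: none
Why: Dianion alkylation: once the carboxylate has formed, the second deprotonation occurs α to the amide, which is more acidic than the position α to a carboxylate, and the amide enolate is alkylated by the reactive α-chloro ether. The new stereocentre is racemic and is erased in step 4.

Step 3
Reactants: 5 rac-4-[(benzyloxy)methyl]-5-[methoxy(methyl)amino]-5-oxopentanoic acid; 6 vinylmagnesium bromide
Product: 8 rac-4-[(benzyloxy)methyl]-5-oxohept-6-enoic acid, via magnesium hemiaminal chelate 7 (not isolated)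
Conditions: CH2=CHMgBr (3.2 equiv), THF, −20 to 0 °C; inverse quench into cold 1 M HCl
Reagents that add atoms: none
Why: Weinreb ketone synthesis: the first equivalent of Grignard reagent makes the magnesium carboxylate, the second adds to the amide to give a chelated tetrahedral intermediate that resists over-addition. The acidic inverse quench releases the vinyl ketone while the liberated amine is protonated and cannot add to the enone.

Step 4
Reactants: 8 rac-4-[(benzyloxy)methyl]-5-oxohept-6-enoic acid
Product: 9 5-[(benzyloxy)methyl]-6-vinyl-3,4-dihydro-2H-pyran-2-one
Conditions: Ac2O (3 equiv), HClO4 (1 mol %), EtOAc, 0 °C, 15 min; NaHCO3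
Reagents that add atoms: none
Why: Acid-catalysed enol lactonisation of a δ-keto acid through the mixed anhydride. Only C4 can enolise (the other α-position is vinylic), so the tetrasubstituted enol double bond, and with it the diene, forms regiospecifically and the stereocentre of 8 disappears.

Step 5
Reactants: 9 5-[(benzyloxy)methyl]-6-vinyl-3,4-dihydro-2H-pyran-2-one; 10 2,6-dimethyl-1,4-benzoquinone
Product: 11 cis-fused Diels–Alder adduct (tricyclic enol δ-lactone ene-dione; C4 methyl, C5–H and C6–CH2OBn on one face)
Conditions: (S)-1-(2-methylphenyl)-3,3-diphenyltetrahydro-1H,3H-pyrrolo[1,2-c][1,3,2]oxazaborole (C24H24BNO, 20 mol %), HN(SO2CF3)2 (18 mol %), CH2Cl2, −78 to −40 °C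
Reagents that add atoms: none
Why: The N-protonated oxazaborolidine binds the quinone carbonyl that is flanked by two CH groups through the lone pair syn to an α-C–H, which activates the adjacent methyl-substituted double bond; 9 then adds by a concerted but asynchronous endo [4+2] cycloaddition in which the bond from the diene CH2 to the methyl-bearing β-carbon (C3–C4) runs ahead of the bond from the fully substituted diene terminus to the quinone CH (C5–C6). The closest known reaction type is the oxazaborolidinium-catalysed Diels–Alder reaction of 2,6-dimethylbenzoquinone with 2-silyloxy-1,3-dienes; the enol-ester donor and the tetrasubstituted terminus of 9 go beyond the dienes used there. Ring A is closed as a cyclohexene in the intermolecular [4+2] mode, with the new C1=C2 double bond inside the enol lactone. C4 is set by the catalyst, whose aryl group covers one face of the bound quinone so that the diene attacks the other; C5 follows from suprafacial addition to the quinone alkene (C5–H cis to the C4 methyl); C6 follows from the ring-locked diene geometry, which holds the CH2OBn arm inside, together with endo approach, which puts that arm cis to the angular methyl. Regioselectivity is needed and should come from pairing the unhindered CH2 terminus with the hindered β-carbon, since the other orientation would join two fully substituted carbons; endo selectivity is reinforced because the exo region is occupied by the catalyst; enantioselectivity rests on the two-point binding (B–O and C–H···O) of the quinone.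

Step 6
Reactants: 11 cis-fused Diels–Alder adduct
Product: 12 trans-fused enol-lactone ene-dione (C5–H anti to the C4 methyl)
Conditions: DBU (0.2 equiv), CH2Cl2, 0 °C to rt
Reagents that add atoms: none
Why: Base-mediated epimerisation through the extended enolate of the ene-dione: C5–H is α to the C7 carbonyl and vinylogously activated by C10=O, and C4 is quaternary, so aromatisation is impossible. The trans-fused isomer is expected to be favoured, as is known for angular-methyl quinone Diels–Alder adducts, and the non-nucleophilic base leaves the enol lactone intact.

Step 7
Reactants: 12 trans-fused enol-lactone ene-dione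
Product: 13 C7 alcohol (γ-hydroxy enone; C7–OH cis to the angular methyl, configuration immaterial)
Conditions: NaBH4, CeCl3·7H2O, MeOH/THF, −78 °C
Reagents that add atoms: none
Why: Luche 1,2-reduction: the C7 carbonyl is flanked by two CH groups, whereas C10=O lies between the quaternary C4 and the methyl-bearing C9, so hydride goes to C7. It should arrive from the face away from the 1,3-related angular methyl; the new stereocentre is removed in step 9.

Step 8
Reactants: 13 C7 alcohol
Product: 14 C7 acetate (γ-acetoxy enone)
Conditions: Ac2O, pyridine, DMAP (5 mol %), CH2Cl2, 0 °C to rt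
Reagents that add atoms: acetic anhydride, CC(=O)OC(C)=O
Why: Standard acylation of a secondary alcohol; it turns the γ-oxygen into a leaving group for the reductive cleavage.

Step 9
Reactants: 14 C7 acetate
Product: 16 ring B enone with C7H2 (enol lactone intact), via deconjugated enone 15 (not isolated)
Conditions: SmI2 (2.5 equiv), THF/MeOH, −78 °C; then DBU (0.2 equiv), CH2Cl2, rt
Reagents that add atoms: none
Why: Reductive cleavage of a γ-acyloxy enone by SmI2 (divalent samarium): two electron transfers to the enone expel acetate and leave a dienolate, whose kinetic α-protonation gives the β,γ-enone; DBU then moves the double bond back into conjugation. Esters, including the enol lactone, are not reduced under these conditions.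

Step 10
Reactants: 16 ring B enone with C7H2
Product: 17 keto ester (C1 ketone, methyl ester arm, C15 benzyl ether, ring B enone)
Conditions: K2CO3 (0.2 equiv), MeOH, 0 °C
Reagents that add atoms: methanol, CO
Why: Methanolysis of an enol ester, which is an activated acyl donor, releases the C1 ketone and the methyl ester. C5 is no longer α to a carbonyl, so the ring fusion cannot epimerise.

Step 11
Reactants: 17 keto ester
Product: 19 C1 enol triflate, via potassium enolate 18 (not isolated)
Conditions: KN(SiMe3)2 (1.05 equiv), THF, −78 °C; PhNTf2, −78 to 0 °C
Reagents that add atoms: N-phenylbis(trifluoromethanesulfonimide), O=S(=O)(N(c1ccccc1)S(=O)(=O)C(F)(F)F)C(F)(F)F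
Why: Kinetic deprotonation of the saturated ketone at C2, its only α-CH (C6 is quaternary), is faster than γ-deprotonation of the ring B enone or deprotonation of the ester; O-sulfonylation then gives the enol triflate regiospecifically.

Step 12
Reactants: 19 C1 enol triflate
Product: 21 ring A methyl enone (1-acetylcyclohexene unit), via ethoxy diene 20 (not isolated)
Conditions: CH2=C(OEt)SnBu3, Pd(PPh3)4 (5 mol %), LiCl, THF, 65 °C; then 1 M HCl, THF, rt
Reagents that add atoms: tributyl(1-ethoxyvinyl)stannane, CCCC[Sn](CCCC)(CCCC)C(=C)OCC; water, O
Why: Stille coupling of an alkenyl triflate with an acetyl-anion equivalent, followed by mild hydrolysis of the enol ether to the methyl ketone; the ester, the benzyl ether and the hindered ring B enone are untouched.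

Step 13
Reactants: 21 ring A methyl enone
Product: 23 spiro δ-lactone diketone (equatorial acetyl at C1, saturated ring B with equatorial C9 methyl), via hydroxy ester 22 (not isolated)
Conditions: H2 (4 atm), Pd(OH)2/C, EtOAc/MeOH, rt; then TsOH·H2O (10 mol %), toluene, 50 °C
Reagents that add atoms: none
Why: One heterogeneous hydrogenation saturates both conjugated alkenes and cleaves the benzyl ether; acid then closes the δ-lactone from the neopentyl alcohol onto the methyl ester, helped by the quaternary C6. Hydrogen should add to C1=C2 from the face opposite the angular methyl and C15, giving the equatorial acetyl group, which is also the thermodynamic epimer; the C9 centre is epimerisable and is removed in step 15.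

Step 14
Reactants: 23 spiro δ-lactone diketone
Product: 24 isopropenyl lactone ketone
Conditions: Ph3PCH3Br, KOtBu, THF, 0 to 40 °C
Reagents that add atoms: methyltriphenylphosphonium bromide, C[P+](c1ccccc1)(c1ccccc1)c1ccccc1.[Br-]
Why: Wittig methylenation of the methyl ketone. The C10 ketone, flanked by the quaternary C4 and the tertiary C9, is far more hindered and the lactone is unreactive toward the ylide; any C1 epimer is equilibrated to the equatorial isomer by the basic medium before olefination.

Step 15
Reactants: 24 isopropenyl lactone ketone
Product: 25 spiro-lactone enone (C8=C9 restored)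
Conditions: IBX (2.5 equiv), DMSO, 75 °C
Reagents that add atoms: none
Why: Dehydrogenation of a ketone to the enone with 2-iodoxybenzoic acid; the C10 ketone can enolise only toward C9, so the double bond returns regiospecifically to C8=C9.

Step 16
Reactants: 25 spiro-lactone enone
Product: 26 C10 spiro-epoxide (vinyl epoxide; C11H2 axial and anti to the angular methyl, oxygen equatorial)
Conditions: Me3SI, KN(SiMe3)2, THF, −10 to 0 °C
Reagents that add atoms: trimethylsulfonium iodide, C[S+](C)C.[I-]
Why: Corey–Chaykovsky epoxidation: dimethylsulfonium methylide adds 1,2 to the enone carbonyl irreversibly and, being small, along the axial trajectory anti to the axial methyl on the neighbouring C4. This sets C10 with the carbon substituent axial and the oxygen equatorial; the lactone is not attacked.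

Step 17
Reactants: 26 C10 spiro-epoxide
Product: 28 C10,C11 diol lactone, via potassium carboxylate 27 (not isolated)
Conditions: KOH, DMSO/H2O, 90 °C; then 1 M HCl to pH 3, EtOAc, rt
Reagents that add atoms: potassium hydroxide, [K+].[OH-]
Why: Base-mediated epoxide opening by SN2 attack at the CH2 carbon keeps the C10–O bond and therefore the C10 configuration. The lactone is saponified at the same time and closes again on acidification.

Step 18
Reactants: 28 C10,C11 diol lactone
Product: 29 tertiary α-hydroxy aldehyde
Conditions: TEMPO (10 mol %), PhI(OAc)2, CH2Cl2, rt
Reagents that add atoms: none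
Why: Oxoammonium-mediated oxidation is selective for the primary alcohol beside the tertiary one and stops at the aldehyde; 29 is used at once.

Step 19
Reactants: 30 ethyl acetoacetate; 31 ethyl nicotinate
Product: 33 ethyl 3,5-dioxo-5-(pyridin-3-yl)pentanoate, via sodium lithium dianion 32 (not isolated)
Conditions: NaH, THF, 0 °C; n-BuLi, 0 °C; 31 (0.5 equiv), 0 °C to rt; 1 M HCl
Reagents that add atoms: none
Why: γ-Acylation of the acetoacetate dianion (Claisen condensation at the more nucleophilic terminal carbon); the second equivalent of dianion takes up the acidic product.

Step 20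
Reactants: 33 ethyl 3,5-dioxo-5-(pyridin-3-yl)pentanoate
Product: 34 4-hydroxy-6-(pyridin-3-yl)-2H-pyran-2-one
Conditions: xylene, 140 °C (−EtOH)
Reagents that add atoms: none
Why: Thermal enol lactonisation of a 3,5-diketo ester: the enol oxygen of the aryl ketone attacks the ester carbonyl (6-exo-trig) and ethanol is lost.

Step 21
Reactants: 29 tertiary α-hydroxy aldehyde; 34 4-hydroxy-6-(pyridin-3-yl)-2H-pyran-2-one
Product: 35 target compound CNP0126103.3
Conditions: EDDA (ethylenediammonium diacetate, 20 mol %), MeCN, 50 °C
Reagents that add atoms: none
Why: Proposed new method: Knoevenagel condensation of pyrone C3′ with the aldehyde gives a 3-alkylidene-pyran-2,4-dione; the tertiary C10 hydroxyl adds to the C4′ carbonyl (5-exo-trig), and the resulting allylic hemiketal ionises and is rehydrated at C11, which restores the conjugated 2-pyrone and cannot go on to a furan because C10 is quaternary; the closest known reaction types are the García González condensation of 1,3-dicarbonyl compounds with α-hydroxy aldehydes and the interrupted Feist–Bénary reaction. Water should add to the planar C11 cation from the less crowded C9 side, and the same epimer is expected from equilibration.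

## Compound list

1 | glutaric anhydride | O=C1CCCC(=O)O1 | starting material
2 | 5-[methoxy(methyl)amino]-5-oxopentanoic acid | CON(C)C(=O)CCCC(=O)O | intermediate
3 | benzyl chloromethyl ether | ClCOCc1ccccc1 | starting material
4 | dilithium enolate carboxylate of 2 | [Li+].[Li+].CON(C)C([O-])=CCCC(=O)[O-] | intermediate
5 | rac-4-[(benzyloxy)methyl]-5-[methoxy(methyl)amino]-5-oxopentanoic acid | CON(C)C(=O)C(COCc1ccccc1)CCC(=O)O | intermediate
6 | vinylmagnesium bromide | C=C[Mg]Br | starting material
7 | magnesium hemiaminal chelate from 5 and 6 | C=CC(O[Mg]Br)(N(C)OC)C(COCc1ccccc1)CCC(=O)O[Mg]Br | intermediate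
8 | rac-4-[(benzyloxy)methyl]-5-oxohept-6-enoic acid | C=CC(=O)C(COCc1ccccc1)CCC(=O)O | intermediate
9 | 5-[(benzyloxy)methyl]-6-vinyl-3,4-dihydro-2H-pyran-2-one | C=CC1=C(COCc2ccccc2)CCC(=O)O1 | intermediate
10 | 2,6-dimethyl-1,4-benzoquinone | CC1=CC(=O)C=C(C)C1=O | starting material
11 | cis-fused Diels–Alder adduct (enol δ-lactone ene-dione; C4 methyl, C5–H and C6–CH2OBn cis) | O=C1CC[C@@]2(COCc3ccccc3)C(=CC[C@]3(C)[C@H]2C(=O)C=C(C)C3=O)O1 | intermediate
12 | trans-fused enol-lactone ene-dione (C5 epimer of 11) | O=C1CC[C@@]2(COCc3ccccc3)C(=CC[C@]3(C)[C@@H]2C(=O)C=C(C)C3=O)O1 | intermediate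
13 | C7 alcohol of 12 (OH cis to the angular methyl) | O=C1CC[C@@]2(COCc3ccccc3)C(=CC[C@]3(C)[C@@H]2[C@@H](O)C=C(C)C3=O)O1 | intermediate
14 | C7 acetate of 13 | O=C1CC[C@@]2(COCc3ccccc3)C(=CC[C@]3(C)[C@@H]2[C@@H](OC(C)=O)C=C(C)C3=O)O1 | intermediate
15 | deconjugated (C7=C8) enone, mixture at C9 | O=C1CC[C@@]2(COCc3ccccc3)C(=CC[C@]3(C)[C@@H]2C=CC(C)C3=O)O1 | intermediate
16 | trans-fused enol-lactone enone with C7H2 (C8=C9–C10=O) | O=C1CC[C@@]2(COCc3ccccc3)C(=CC[C@]3(C)[C@@H]2CC=C(C)C3=O)O1 | intermediate
17 | keto ester: C1 ketone, C6 bearing CH2OBn and CH2CH2CO2Me, ring B enone | O=C1CC[C@]2(C)[C@H](CC=C(C)C2=O)[C@@]1(COCc1ccccc1)CCC(=O)OC | intermediate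
18 | potassium C1 enolate of 17 | [K+].[O-]C1=CC[C@]2(C)[C@H](CC=C(C)C2=O)[C@@]1(COCc1ccccc1)CCC(=O)OC | intermediate
19 | C1 enol triflate | O=S(=O)(OC1=CC[C@]2(C)[C@H](CC=C(C)C2=O)[C@@]1(COCc1ccccc1)CCC(=O)OC)C(F)(F)F | intermediate
20 | 1-ethoxyvinyl diene at C1 | C=C(OCC)C1=CC[C@]2(C)[C@H](CC=C(C)C2=O)[C@@]1(COCc1ccccc1)CCC(=O)OC | intermediate
21 | ring A methyl enone (acetyl on C1=C2) | CC(=O)C1=CC[C@]2(C)[C@H](CC=C(C)C2=O)[C@@]1(COCc1ccccc1)CCC(=O)OC | intermediate
22 | hydroxy ester diketone (C15 OH free, acetyl at C1, saturated ring B, mixture at C9) | CC(=O)[C@@H]1CC[C@]2(C)[C@H](CCC(C)C2=O)[C@@]1(CO)CCC(=O)OC | intermediate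
23 | spiro δ-lactone diketone (equatorial C1 acetyl, equatorial C9 methyl) | CC(=O)[C@@H]1CC[C@]2(C)[C@H](CC[C@H](C)C2=O)[C@@]12CCC(=O)OC2 | intermediate
24 | spiro δ-lactone with C1 isopropenyl and saturated C10 ketone | C=C(C)[C@@H]1CC[C@]2(C)[C@H](CC[C@H](C)C2=O)[C@@]12CCC(=O)OC2 | intermediate
25 | spiro-lactone enone (C8=C9–C10=O) | C=C(C)[C@@H]1CC[C@]2(C)[C@H](CC=C(C)C2=O)[C@@]12CCC(=O)OC2 | intermediate
26 | C10 spiro-epoxide (C11H2 anti to the angular methyl) | C=C(C)[C@@H]1CC[C@]2(C)[C@H](CC=C(C)[C@]23CO3)[C@@]12CCC(=O)OC2 | intermediate
27 | potassium carboxylate of the seco acid triol | [K+].C=C(C)[C@@H]1CC[C@]2(C)[C@H](CC=C(C)[C@]2(O)CO)[C@@]1(CO)CCC(=O)[O-] | intermediate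
28 | C10,C11 diol lactone | C=C(C)[C@@H]1CC[C@]2(C)[C@H](CC=C(C)[C@]2(O)CO)[C@@]12CCC(=O)OC2 | intermediate
29 | tertiary α-hydroxy aldehyde (C10–OH, C11 aldehyde) | C=C(C)[C@@H]1CC[C@]2(C)[C@H](CC=C(C)[C@]2(O)C=O)[C@@]12CCC(=O)OC2 | intermediate
30 | ethyl acetoacetate | CCOC(=O)CC(C)=O | starting material
31 | ethyl nicotinate | CCOC(=O)c1cccnc1 | starting material
32 | sodium lithium dianion of ethyl acetoacetate | [Na+].[Li+].[CH2-]C(=O)[CH-]C(=O)OCC | intermediate
33 | ethyl 3,5-dioxo-5-(pyridin-3-yl)pentanoate | CCOC(=O)CC(=O)CC(=O)c1cccnc1 | intermediate
34 | 4-hydroxy-6-(pyridin-3-yl)-2H-pyran-2-one | O=c1cc(O)cc(-c2cccnc2)o1 | intermediate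
35 | CNP0126103.3 | C=C(C)[C@@H]1CC[C@]2(C)[C@H](CC=C(C)[C@@]23Oc2cc(-c4cccnc4)oc(=O)c2[C@@H]3O)[C@@]12CCC(=O)OC2 | target

## Step count and least certain steps

Total: 21 steps. Longest linear sequence: 19 steps (steps 1–18 and 21); steps 19–20 form the short pyrone branch.

**Step 21 (final spiro-annulation).** Condensation at the neopentyl aldehyde may be slow, so that α-ketol rearrangement of 29 or addition of a second pyrone competes, and C11 may not equilibrate fully to one epimer. The fallback uses known reactions, sets out from 29 and 34 and returns at 35. Compound 34 is iodinated at C3′ (N-iodosuccinimide, MeCN) to 4-hydroxy-3-iodo-6-(pyridin-3-yl)-2H-pyran-2-one F1 and O-methylated under Mitsunobu conditions (MeOH, PPh3, diisopropyl azodicarboxylate) to 3-iodo-4-methoxy-6-(pyridin-3-yl)-2H-pyran-2-one F2. Aldehyde 29 is silylated (Me3SiOTf, 2,6-lutidine) to the C10 trimethylsilyl ether aldehyde F3. Nozaki–Hiyama–Kishi coupling of F2 with F3 (CrCl2, divalent chromium, with catalytic NiCl2, DMF) should give, under non-chelating Felkin–Anh control, the C11 carbinol F4. Bu4NF removes the silyl group to give the diol F5, whose tertiary alkoxide closes the dihydrofuran by addition–elimination at C4′ with loss of methoxide, giving 35.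

**Step 5 (key step).** The tetrasubstituted diene terminus disfavours the reactive s-cis conformer, so conversion may be poor and the activated quinone may be diverted into Michael-type or ene pathways; a slow catalysed reaction would also let the uncatalysed background erode the enantioselectivity. The fallback keeps the same bond formation but gives up catalysis; it sets out from 9 and 10 and returns at 16. Thermal cycloaddition (toluene, 90 °C) gives the racemic cis adduct F6, DBU gives the racemic trans adduct F7, and Luche reduction gives the racemic C7 alcohol F8. Esterification with (S)-2-methoxy-2-phenylacetic acid (N,N′-dicyclohexylcarbodiimide, DMAP) gives two diastereomers; the (S)-O-methylmandelate F9 with the configuration of 13 is separated and submitted to the SmI2/DBU conditions of step 9, with the mandelate as leaving group, to give 16.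

**Step 6 (epimerisation).** The equilibrium may be incomplete or unfavourable, because both ring-fusion isomers carry 1,3-diaxial interactions around the two quaternary carbons. The fallback replaces thermodynamic by kinetic control, from 11 to 12: irreversible deprotonation (KN(SiMe3)2, THF, −78 °C) gives the potassium dienolate F10, which is protonated at C5 by a bulky donor (2,6-di-tert-butyl-4-methylphenol) from the face opposite the angular methyl and the benzyloxymethyl arm.

**Step 15 (dehydrogenation).** Enolisation of the hindered C10 ketone toward the tertiary C9 may be slow, so conversion stalls and oxidation elsewhere (α to the lactone, allylic positions) can compete. The fallback goes from 24 to 25 in two stages: soft enolisation (Me3SiOTf, Et3N) to the silyl enol ether F11, then Saegusa–Ito oxidation with Pd(OAc)2 in MeCN.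

**Step 17 (epoxide opening).** Attack at the neopentyl-type CH2 is slow, so hydroxide may instead open the vinyl epoxide with allylic transposition at C8 or isomerise it. The fallback goes from 26 to 29 and bypasses 28: sodium thiophenolate (PhSNa, DMF) opens the epoxide at CH2 to the β-hydroxy sulfide F12, NaIO4 gives the sulfoxide F13, and Pummerer rearrangement ((CF3CO)2O, 2,6-lutidine) followed by aqueous NaHCO3 releases aldehyde 29.

## Further compounds

F1 | step 21 | 4-hydroxy-3-iodo-6-(pyridin-3-yl)-2H-pyran-2-one | O=c1oc(-c2cccnc2)cc(O)c1I
F2 | step 21 | 3-iodo-4-methoxy-6-(pyridin-3-yl)-2H-pyran-2-one | COc1cc(-c2cccnc2)oc(=O)c1I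
F3 | step 21 | C10 trimethylsilyl ether of aldehyde 29 | C=C(C)[C@@H]1CC[C@]2(C)[C@H](CC=C(C)[C@]2(O[Si](C)(C)C)C=O)[C@@]12CCC(=O)OC2
F4 | step 21 | C11 carbinol from coupling of F2 and F3 (C10 silyl ether, 4′-methoxy pyrone) | C=C(C)[C@@H]1CC[C@]2(C)[C@H](CC=C(C)[C@]2(O[Si](C)(C)C)[C@@H](O)c2c(OC)cc(-c3cccnc3)oc2=O)[C@@]12CCC(=O)OC2
F5 | step 21 | C10,C11 diol with 4′-methoxy pyrone | C=C(C)[C@@H]1CC[C@]2(C)[C@H](CC=C(C)[C@]2(O)[C@@H](O)c2c(OC)cc(-c3cccnc3)oc2=O)[C@@]12CCC(=O)OC2
F6 | step 5 | racemic cis adduct (racemate of 11; one enantiomer drawn) | O=C1CC[C@@]2(COCc3ccccc3)C(=CC[C@]3(C)[C@H]2C(=O)C=C(C)C3=O)O1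
F7 | step 5 | racemic trans adduct (racemate of 12; one enantiomer drawn) | O=C1CC[C@@]2(COCc3ccccc3)C(=CC[C@]3(C)[C@@H]2C(=O)C=C(C)C3=O)O1
F8 | step 5 | racemic C7 alcohol (racemate of 13; one enantiomer drawn) | O=C1CC[C@@]2(COCc3ccccc3)C(=CC[C@]3(C)[C@@H]2[C@@H](O)C=C(C)C3=O)O1
F9 | step 5 | (S)-O-methylmandelate of 13 | O=C1CC[C@@]2(COCc3ccccc3)C(=CC[C@]3(C)[C@@H]2[C@@H](OC(=O)[C@@H](OC)c2ccccc2)C=C(C)C3=O)O1
F10 | step 6 | potassium dienolate of 11 | [K+].O=C1CC[C@@]2(COCc3ccccc3)C(=CC[C@]3(C)C2=C([O-])C=C(C)C3=O)O1
F11 | step 15 | C10 trimethylsilyl enol ether of 24 | C=C(C)[C@@H]1CC[C@]2(C)[C@H](CCC(C)=C2O[Si](C)(C)C)[C@@]12CCC(=O)OC2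
F12 | step 17 | β-hydroxy phenyl sulfide from 26 | C=C(C)[C@@H]1CC[C@]2(C)[C@H](CC=C(C)[C@]2(O)CSc2ccccc2)[C@@]12CCC(=O)OC2
F13 | step 17 | β-hydroxy phenyl sulfoxide (mixture at sulfur) | C=C(C)[C@@H]1CC[C@]2(C)[C@H](CC=C(C)[C@]2(O)CS(=O)c2ccccc2)[C@@]12CCC(=O)OC2
A1 | alternative 1 | tricyclic hydroxy acetate with exocyclic methylene | CC1(C)[C@@H](O)CC[C@@]2(CO[Si](C)(C)C(C)(C)C)[C@H]1CC[C@]1(C)[C@@H]2CCC(=C)[C@H]1COC(C)=O
A2 | alternative 1 | acyclic (S)-epoxy tetraene acetate | CC1(C)O[C@H]1CC/C(CO[Si](C)(C)C(C)(C)C)=C/CC/C(C)=C/CC/C(C)=C/COC(C)=O
A3 | alternative 2 | trans-fused nitro-octalin spiro-lactone | C=C(C)[C@@H]1CC[C@]2(C)[C@H](C=C[C@@H](C)[C@H]2[N+](=O)[O-])[C@@]12CCC(=O)OC2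
A4 | alternative 2 | open-chain nitro triene spiro-lactone | C=C(C)[C@H](CC/C(C)=C/[N+](=O)[O-])[C@@]1(/C=C/C=C/C)CCC(=O)OC1
A5 | alternative 3 | bicyclic spiro-lactone methylcyclohexenone (identical with 25) | C=C(C)[C@@H]1CC[C@]2(C)[C@H](CC=C(C)C2=O)[C@@]12CCC(=O)OC2
A6 | alternative 3 | tricyclic gem-dimethyl ketone with angular hydroxymethyl | CC1(C)C(=O)CC[C@@]2(CO)[C@H]1CC[C@]1(C)[C@@H]2CC=C(C)C1=O
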